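**Plan**

1. Retrosynthesis: the acid is cut first at the (2Z) C2=C1′ alkene (Still–Gennari olefination; the furan, the only ring, arrives intact in 3-(furan-3-yl)propanal), then at the C5–isopropenyl bond (Zweifel olefination of a C5–B bond), then at C4–C5 and C6–C7 together (conjunctive cross-coupling).
2. Enabling feature: the single stereocentre C5 is a CH between the saturated C4H2 of the acid tether and the allylic C6H2 that leads into the (7E)-C7=C8(CH3) alkene, and it carries the isopropenyl group. C5–C6 is therefore the vinyl unit of a vinylboron ate complex, C4 the carbon that migrates from boron, C7 the alkenyl electrophile carbon, and boron on C5 the placeholder for isopropenyl.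
3. Forward: nerol → neryl bromide → propargylation → carboalumination/bromination gives the C14 alkenyl bromide; but-3-en-1-ol → silyl ether → hydroboration gives the C4 boronate. Both are joined with vinyllithium, isopropenyl is installed, the silyloxy end is oxidised to the methyl ester, α-phosphonylated, olefinated with the furyl aldehyde and saponified. No ring is formed anywhere in the route.
4. Stereochemistry: C5 (R) comes from the chiral palladium catalyst of the coupling and passes through the Zweifel step with retention; 7E from syn-carboalumination, 11Z from nerol, 2Z from the Still–Gennari olefination.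

Key step: step 7

Assumption: one antipode of MandyPhos leads to the (5R)-boronate; which one is to be settled on a model coupling, and the route is written for that antipode.

**Route**

Step 1
Reactants: 1 nerol
Product: 2 neryl bromide, (2Z)-1-bromo-3,7-dimethylocta-2,6-diene
Conditions: PBr3, Et2O, −10 °C
Reagents that add atoms: phosphorus tribromide, BrP(Br)Br
Why: Allylic bromination of the primary alcohol with PBr3 (SN2 displacement on the alkyl phosphite) at low temperature should give the bromide without scrambling the (Z)-alkene.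

Step 2
Reactants: 2 neryl bromide; 3 1-(trimethylsilyl)propyne
Product: 6 (5Z)-6,10-dimethylundeca-5,9-dien-1-yne, via lithiated silylpropyne 4 (not isolated), via silylated enyne 5 (not isolated)
Conditions: 3, n-BuLi, THF, −78 °C; then 2, −78 → 0 °C; then Bu4NF, THF, rt
Reagents that add atoms: none
Why: Propargylic lithiation of the silylpropyne and SN2 alkylation at the primary allylic bromide (silyl-directed propargylation), the silyl group steering attack to the propargyl terminus and being removed by fluoride in the same flask, should give the 1,5-enyne with the (Z)-alkene untouched.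

Step 3
Reactants: 6 (5Z)-6,10-dimethylundeca-5,9-dien-1-yne
Product: 8 (1E,5Z)-1-bromo-2,6,10-trimethylundeca-1,5,9-triene, via alkenyldimethylalane 7 (not isolated)
Conditions: Me3Al, Cp2ZrCl2 (25 mol %), CH2Cl2, 0 °C → rt; then NBS, THF, −30 → 0 °C
Reagents that add atoms: trimethylaluminium, C[Al](C)C; N-bromosuccinimide, O=C1CCC(=O)N1Br
Why: Zirconium-catalysed carboalumination (Negishi carboalumination) adds methyl and aluminium syn across the terminal alkyne with aluminium at C1, and bromodealumination with NBS occurs with retention, so the (1E)-bromide should result while the two trisubstituted alkenes stay inert.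

Step 4
Reactants: 9 but-3-en-1-ol
Product: 10 (but-3-en-1-yloxy)(tert-butyl)dimethylsilane
Conditions: TBSCl, imidazole, CH2Cl2, 0 °C → rt
Reagents that add atoms: tert-butyldimethylsilyl chloride, CC(C)(C)[Si](C)(C)Cl
Why: Imidazole-promoted silylation of a primary alcohol (silyl ether formation) gives a group that tolerates the organolithium, palladium and iodine steps ahead.

Step 5
Reactants: 10 (but-3-en-1-yloxy)(tert-butyl)dimethylsilane
Product: 11 tert-butyldimethyl[4-(4,4,5,5-tetramethyl-1,3,2-dioxaborolan-2-yl)butoxy]silane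
Conditions: pinacolborane, RhCl(PPh3)3 (1 mol %), CH2Cl2, rt
Reagents that add atoms: pinacolborane, CC1(C)OBOC1(C)C
Why: Rhodium-catalysed hydroboration of the terminal alkene with pinacolborane should deliver boron to the terminal carbon (anti-Markovnikov) and leave the silyl ether alone.

Step 6
Reactants: 12 tetravinylstannane
Product: 13 vinyllithium (halide-free, stored as a titrated THF solution)
Conditions: n-BuLi, pentane, 0 °C → rt; solid filtered and washed, then dissolved in THF
Reagents that add atoms: n-butyllithium, [Li]CCCC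
Why: Tin–lithium exchange (transmetalation) between tetravinylstannane and n-BuLi precipitates halide-free vinyllithium from pentane, the form needed so that no lithium halide enters the coupling.

Step 7
Reactants: 11 tert-butyldimethyl[4-(pinacolboryl)butoxy]silane; 13 vinyllithium; 8 (1E,5Z)-1-bromo-2,6,10-trimethylundeca-1,5,9-triene
Product: 15 tert-butyldimethyl{[(5R,7E,11Z)-8,12,16-trimethyl-5-(4,4,5,5-tetramethyl-1,3,2-dioxaborolan-2-yl)heptadeca-7,11,15-trien-1-yl]oxy}silane, via vinylboron ate complex 14 (not isolated)
Conditions: 11, 13, THF, 0 °C → rt; then 8, Pd(OAc)2 (3 mol %), MandyPhos (3.6 mol %), NaOTf (2 equiv), THF, 60 °C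
Reagents that add atoms: none
Why: Vinyllithium 13 adds to the boron of 11 to give the four-coordinate boronate 14, zerovalent palladium formed from Pd(OAc)2 and MandyPhos inserts into the C–Br bond of 8, NaOTf exchanges bromide for triflate, and the resulting cationic divalent alkenylpalladium binds the vinyl group of 14. The 4-silyloxybutyl group then shifts from boron to the α-carbon anti to palladium (C4–C5 bond) while the β-carbon becomes bound to palladium, and reductive elimination joins that CH2 to the alkenyl carbon (C6–C7 bond) with retention of the (E)-geometry. The closest known reaction type is the enantioselective palladium-catalysed conjunctive cross-coupling of vinylboron ate complexes with alkenyl triflates, or with alkenyl halides in the presence of a triflate salt, and the 2,2-disubstituted alkenyl bromide is a more hindered member of that electrophile class. No ring is closed. The C5 stereocentre is set by the chiral MandyPhos–palladium complex, which selects the enantioface of the boron-bound vinyl group, the ligand antipode being chosen for (R). The step needs the metallate shift to outrun direct Suzuki-type transfer of the vinyl group and β-hydride elimination, which the wide-bite-angle ferrocenyl diphosphine, the halide-free vinyllithium and the triflate additive should secure, while the (5Z)- and C9 alkenes of 8 are spectators.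

Step 8
Reactants: 15 secondary boronate from step 7; 16 2-bromopropene
Product: 20 tert-butyldimethyl{[(5R,7E,11Z)-8,12,16-trimethyl-5-(prop-1-en-2-yl)heptadeca-7,11,15-trien-1-yl]oxy}silane, via isopropenyllithium 17 (not isolated), via isopropenylboron ate complex 18 (not isolated), via iodoalkyl boronate 19 (not isolated)
Conditions: 16, t-BuLi, Et2O/THF, −78 °C; then 15, −78 °C; I2, MeOH, −78 °C; NaOMe, MeOH, −78 °C → rt
Reagents that add atoms: none
Why: Zweifel olefination, in which bromine–lithium exchange gives isopropenyllithium that forms the ate complex, iodine induces a 1,2-shift of C5 from boron to carbon with retention of configuration, and methoxide triggers anti elimination of boron and iodide to the 1,1-disubstituted alkene, so the C5 stereocentre is transferred unchanged.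

Step 9
Reactants: 20 silyl ether from step 8
Product: 21 (5R,7E,11Z)-8,12,16-trimethyl-5-(prop-1-en-2-yl)heptadeca-7,11,15-trien-1-ol
Conditions: Bu4NF, THF, 0 °C → rt
Reagents that add atoms: none
Why: Fluoride-mediated desilylation of the primary silyl ether, driven by Si–F bond formation, leaves the tetraene untouched.

Step 10
Reactants: 21 primary alcohol from step 9
Product: 23 (5R,7E,11Z)-8,12,16-trimethyl-5-(prop-1-en-2-yl)heptadeca-7,11,15-trienoic acid, via aldehyde 22 (not isolated)
Conditions: TEMPO (20 mol %), PhI(OAc)2, MeCN/H2O, rt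
Reagents that add atoms: water, O
Why: Nitroxyl-catalysed oxidation (TEMPO with PhI(OAc)2 as terminal oxidant) takes the primary alcohol through the aldehyde and its hydrate to the acid without touching the alkenes, and C5 is too remote to epimerise.

Step 11
Reactants: 23 carboxylic acid from step 10
Product: 24 methyl (5R,7E,11Z)-8,12,16-trimethyl-5-(prop-1-en-2-yl)heptadeca-7,11,15-trienoate
Conditions: MeI, K2CO3, DMF, rt
Reagents that add atoms: iodomethane, CI
Why: SN2 O-alkylation of the potassium carboxylate with iodomethane (esterification) is mild enough for the polyene.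

Step 12
Reactants: 24 methyl ester from step 11
Product: 27 methyl (5R,7E,11Z)-2-[bis(2,2,2-trifluoroethoxy)phosphoryl]-8,12,16-trimethyl-5-(prop-1-en-2-yl)heptadeca-7,11,15-trienoate (mixture of C2 epimers), via lithium ester enolate 25 (not isolated), via ketene acetal phosphate 26 (not isolated)
Conditions: LiN(i-Pr)2 (1.1 equiv), THF, −78 °C; ClP(O)(OCH2CF3)2; then LiN(i-Pr)2 (2.2 equiv), −78 → −20 °C; aq. NH4Cl
Reagents that add atoms: bis(2,2,2-trifluoroethyl) phosphorochloridate, O=P(Cl)(OCC(F)(F)F)OCC(F)(F)F
Why: Enolate phosphorylation followed by vinyl phosphate–phosphonate rearrangement, in which the lithium enolate is phosphorylated by the chlorophosphate and excess lithium amide shifts phosphorus from oxygen to carbon (1,3-shift) because the doubly stabilised phosphonoacetate anion is the thermodynamic sink; C2 forms as a mixture of epimers, which is of no consequence since that centre becomes sp2 in step 16.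

Step 13
Reactants: 28 furan-3-carbaldehyde
Product: 29 ethyl (2E)-3-(furan-3-yl)prop-2-enoate
Conditions: Ph3P=CHCO2Et, CH2Cl2, rt
Reagents that add atoms: ethyl (triphenylphosphoranylidene)acetate, CCOC(=O)C=P(c1ccccc1)(c1ccccc1)c1ccccc1
Why: Wittig olefination with a stabilised ylide gives the conjugated ester, whose geometry is irrelevant because the alkene is reduced next.

Step 14
Reactants: 29 ethyl (2E)-3-(furan-3-yl)prop-2-enoate
Product: 30 ethyl 3-(furan-3-yl)propanoate
Conditions: H2 (1 atm), Pd/C (5 %), EtOAc, rt, stopped at one equivalent of H2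
Reagents that add atoms: none
Why: Heterogeneous catalytic hydrogenation reduces the conjugated disubstituted alkene much faster than the aromatic furan, so at 1 atm with monitoring only the side-chain alkene should be saturated.

Step 15
Reactants: 30 ethyl 3-(furan-3-yl)propanoate
Product: 31 3-(furan-3-yl)propanal
Conditions: i-Bu2AlH, CH2Cl2, −78 °C; aq. potassium sodium tartrate
Reagents that add atoms: none
Why: Partial reduction of the ester with i-Bu2AlH at −78 °C stops at the tetrahedral aluminium hemiacetal, which releases the aldehyde on work-up.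

Step 16
Reactants: 27 phosphonate from step 12; 31 3-(furan-3-yl)propanal
Product: 33 methyl (2Z,5R,7E,11Z)-2-[3-(furan-3-yl)propylidene]-8,12,16-trimethyl-5-(prop-1-en-2-yl)heptadeca-7,11,15-trienoate, via potassium phosphonate carbanion 32 (not isolated)
Conditions: KN(SiMe3)2, 18-crown-6, THF, −78 °C; then 31, −78 °C
Reagents that add atoms: none
Why: Still–Gennari olefination, in which the trifluoroethyl phosphonate anion with a crown-ether-separated potassium counter-ion adds to the aldehyde and eliminates fast and irreversibly from the kinetic adduct, which should place the ester cis to the furylethyl chain, that is the (2Z)-alkene, the base being consumed by the acidic phosphonate before the enolisable aldehyde is added.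

Step 17
Reactants: 33 methyl ester from step 16
Product: 34 (2Z,5R,7E,11Z)-2-[3-(furan-3-yl)propylidene]-8,12,16-trimethyl-5-(prop-1-en-2-yl)heptadeca-7,11,15-trienoic acid (CNP0235819.1)
Conditions: LiOH, THF/MeOH/H2O, 40 °C; then 1 M HCl to pH 4, 0 °C
Reagents that add atoms: lithium hydroxide, [Li+].[OH-]
Why: Saponification of the methyl ester by hydroxide (acyl substitution) and careful acidification should release the acid without isomerising the (2Z)-alkene or harming the furan.

**Compound list**

1 | nerol, (2Z)-3,7-dimethylocta-2,6-dien-1-ol | CC(C)=CCC/C(C)=C\CO | starting material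
2 | neryl bromide, (2Z)-1-bromo-3,7-dimethylocta-2,6-diene | CC(C)=CCC/C(C)=C\CBr | intermediate
3 | 1-(trimethylsilyl)propyne | CC#C[Si](C)(C)C | starting material
4 | 3-lithio-1-(trimethylsilyl)propyne | [Li]CC#C[Si](C)(C)C | intermediate
5 | trimethyl[(5Z)-6,10-dimethylundeca-5,9-dien-1-yn-1-yl]silane | C[Si](C)(C)C#CCC/C=C(/C)CCC=C(C)C | intermediate
6 | (5Z)-6,10-dimethylundeca-5,9-dien-1-yne | C#CCC/C=C(/C)CCC=C(C)C | intermediate
7 | dimethyl[(1E,5Z)-2,6,10-trimethylundeca-1,5,9-trien-1-yl]alane | C[Al](C)/C=C(\C)CC/C=C(/C)CCC=C(C)C | intermediate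
8 | (1E,5Z)-1-bromo-2,6,10-trimethylundeca-1,5,9-triene | Br/C=C(\C)CC/C=C(/C)CCC=C(C)C | intermediate
9 | but-3-en-1-ol | C=CCCO | starting material
10 | (but-3-en-1-yloxy)(tert-butyl)dimethylsilane | C=CCCO[Si](C)(C)C(C)(C)C | intermediate
11 | tert-butyldimethyl[4-(4,4,5,5-tetramethyl-1,3,2-dioxaborolan-2-yl)butoxy]silane | CC(C)(C)[Si](C)(C)OCCCCB1OC(C)(C)C(C)(C)O1 | intermediate
12 | tetravinylstannane | C=C[Sn](C=C)(C=C)C=C | starting material
13 | vinyllithium | [Li]C=C | intermediate
14 | lithium [4-(tert-butyldimethylsilyloxy)butyl](ethenyl)(pinacolato)borate | [Li+].C=C[B-]1(CCCCO[Si](C)(C)C(C)(C)C)OC(C)(C)C(C)(C)O1 | intermediate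
15 | tert-butyldimethyl{[(5R,7E,11Z)-8,12,16-trimethyl-5-(4,4,5,5-tetramethyl-1,3,2-dioxaborolan-2-yl)heptadeca-7,11,15-trien-1-yl]oxy}silane | CC1(C)OB(OC1(C)C)[C@@H](C/C=C(\C)CC/C=C(/C)CCC=C(C)C)CCCCO[Si](C)(C)C(C)(C)C | intermediate
16 | 2-bromopropene | CC(Br)=C | starting material
17 | isopropenyllithium | [Li]C(C)=C | intermediate
18 | lithium (5R)-alkyl(isopropenyl)(pinacolato)borate formed from 15 and 17 | [Li+].C=C(C)[B-]1(OC(C)(C)C(C)(C)O1)[C@@H](C/C=C(\C)CC/C=C(/C)CCC=C(C)C)CCCCO[Si](C)(C)C(C)(C)C | intermediate
19 | β-iodoalkyl boronate, 1-iodo-2-methyl-2-(pinacolboryl)-3-substituted chain with C5 (R) and the new boron-bearing carbon undefined | ICC(C)(B1OC(C)(C)C(C)(C)O1)[C@@H](C/C=C(\C)CC/C=C(/C)CCC=C(C)C)CCCCO[Si](C)(C)C(C)(C)C | intermediate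
20 | tert-butyldimethyl{[(5R,7E,11Z)-8,12,16-trimethyl-5-(prop-1-en-2-yl)heptadeca-7,11,15-trien-1-yl]oxy}silane | C=C(C)[C@@H](C/C=C(\C)CC/C=C(/C)CCC=C(C)C)CCCCO[Si](C)(C)C(C)(C)C | intermediate
21 | (5R,7E,11Z)-8,12,16-trimethyl-5-(prop-1-en-2-yl)heptadeca-7,11,15-trien-1-ol | C=C(C)[C@@H](C/C=C(\C)CC/C=C(/C)CCC=C(C)C)CCCCO | intermediate
22 | (5R,7E,11Z)-8,12,16-trimethyl-5-(prop-1-en-2-yl)heptadeca-7,11,15-trienal | C=C(C)[C@@H](C/C=C(\C)CC/C=C(/C)CCC=C(C)C)CCCC=O | intermediate
23 | (5R,7E,11Z)-8,12,16-trimethyl-5-(prop-1-en-2-yl)heptadeca-7,11,15-trienoic acid | C=C(C)[C@@H](C/C=C(\C)CC/C=C(/C)CCC=C(C)C)CCCC(=O)O | intermediate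
24 | methyl (5R,7E,11Z)-8,12,16-trimethyl-5-(prop-1-en-2-yl)heptadeca-7,11,15-trienoate | C=C(C)[C@@H](C/C=C(\C)CC/C=C(/C)CCC=C(C)C)CCCC(=O)OC | intermediate
25 | lithium enolate of ester 24 | C=C(C)[C@@H](C/C=C(\C)CC/C=C(/C)CCC=C(C)C)CCC=C(OC)O[Li] | intermediate
26 | ketene acetal phosphate of ester 24, 1-methoxyalk-1-en-1-yl bis(2,2,2-trifluoroethyl) phosphate | C=C(C)[C@@H](C/C=C(\C)CC/C=C(/C)CCC=C(C)C)CCC=C(OC)OP(=O)(OCC(F)(F)F)OCC(F)(F)F | intermediate
27 | methyl (5R,7E,11Z)-2-[bis(2,2,2-trifluoroethoxy)phosphoryl]-8,12,16-trimethyl-5-(prop-1-en-2-yl)heptadeca-7,11,15-trienoate, C2 epimers | C=C(C)[C@@H](C/C=C(\C)CC/C=C(/C)CCC=C(C)C)CCC(C(=O)OC)P(=O)(OCC(F)(F)F)OCC(F)(F)F | intermediate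
28 | furan-3-carbaldehyde | O=Cc1ccoc1 | starting material
29 | ethyl (2E)-3-(furan-3-yl)prop-2-enoate | CCOC(=O)/C=C/c1ccoc1 | intermediate
30 | ethyl 3-(furan-3-yl)propanoate | CCOC(=O)CCc1ccoc1 | intermediate
31 | 3-(furan-3-yl)propanal | O=CCCc1ccoc1 | intermediate
32 | potassium salt of the C2 carbanion of phosphonate 27 | [K+].C=C(C)[C@@H](C/C=C(\C)CC/C=C(/C)CCC=C(C)C)CC[C-](C(=O)OC)P(=O)(OCC(F)(F)F)OCC(F)(F)F | intermediate
33 | methyl (2Z,5R,7E,11Z)-2-[3-(furan-3-yl)propylidene]-8,12,16-trimethyl-5-(prop-1-en-2-yl)heptadeca-7,11,15-trienoate | C=C(C)[C@@H](C/C=C(\C)CC/C=C(/C)CCC=C(C)C)CC/C(=C/CCc1ccoc1)C(=O)OC | intermediate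
34 | (2Z,5R,7E,11Z)-2-[3-(furan-3-yl)propylidene]-8,12,16-trimethyl-5-(prop-1-en-2-yl)heptadeca-7,11,15-trienoic acid | C=C(C)[C@@H](C/C=C(\C)CC/C=C(/C)CCC=C(C)C)CC/C(=C/CCc1ccoc1)C(=O)O | target

**Step count**

Total: 17 steps. Longest linear sequence: 11 steps (1, 2, 3, 7, 8, 9, 10, 11, 12, 16, 17, from nerol).

**Steps most likely to fail**

Step 7. Oxidative addition into the hindered 2,2-disubstituted alkenyl bromide and binding of the ate complex may be slow, so that direct transfer of the vinyl group, β-hydride elimination or poor facial selection take over. The fallback sets out from enyne 6 and boronate 11 and returns at 15, using sparteine-mediated lithiation–borylation in place of palladium. Enyne 6 is carboaluminated as in step 3 to alane 7, which n-BuLi turns into the lithium butyl(dimethyl)alkenylalanate F1. Ethylene oxide opens on its alkenyl carbon with retention to give (3E,7Z)-4,8,12-trimethyltrideca-3,7,11-trien-1-ol F2. N,N-Diisopropylcarbamoyl chloride converts this alcohol into the N,N-diisopropylcarbamate F3. s-BuLi with (+)-sparteine in Et2O at −78 °C removes one enantiotopic O–CH2 proton to give the (1R)-1-lithio carbamate F4. Boronate 11 adds with retention to form the lithium boronate complex F5. On warming to 35 °C the silyloxybutyl group shifts from boron to carbon with inversion and expels the carbamate, which should give 15; C4–C5 is again made by a 1,2-shift, while C6–C7 comes from the epoxide opening.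

Step 12. Phosphorylation may stop at oxygen, or the amide base or the enolate may attack the electrophilic trifluoroethyl phosphate with loss of trifluoroethoxide. The fallback sets out from ester 24 and returns at 27, forming the C–P bond with a trivalent phosphorus chloride and exchanging the ester groups afterwards. Enolate 25 is treated with ClP(OEt)2 at −78 °C to give methyl 2-(diethoxyphosphanyl) ester F6, which H2O2 oxidises to the diethyl phosphonate F7. Me3SiBr with pyridine in CH2Cl2 cleaves both ethyl groups to the bis(trimethylsilyl) phosphonate F8. (COCl)2 with catalytic DMF gives the phosphonic dichloride F9, and CF3CH2OH with Et3N converts it into 27.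

Step 3. NBS may brominate the two trisubstituted alkenes in competition with bromodealumination, or the alane may be protonated. The fallback sets out from enyne 6 (through alane 7) and returns at 8. The alane is quenched with I2 in THF at −30 °C, the usual and more selective halogenolysis, to give (1E,5Z)-1-iodo-2,6,10-trimethylundeca-1,5,9-triene F10. t-BuLi in Et2O at −78 °C exchanges iodine for lithium with retention to give the (1E,5Z)-alkenyllithium F11, and 1,2-dibromotetrachloroethane brominates it to 8.

**Further compounds**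

F1 | step 7 | lithium butyl(dimethyl)[(1E,5Z)-2,6,10-trimethylundeca-1,5,9-trien-1-yl]alanate | [Li+].CCCC[Al-](C)(C)/C=C(\C)CC/C=C(/C)CCC=C(C)C
F2 | step 7 | (3E,7Z)-4,8,12-trimethyltrideca-3,7,11-trien-1-ol | OCC/C=C(\C)CC/C=C(/C)CCC=C(C)C
F3 | step 7 | (3E,7Z)-4,8,12-trimethyltrideca-3,7,11-trien-1-yl N,N-diisopropylcarbamate | CC(C)N(C(C)C)C(=O)OCC/C=C(\C)CC/C=C(/C)CCC=C(C)C
F4 | step 7 | (1R,3E,7Z)-1-lithio-4,8,12-trimethyltrideca-3,7,11-trien-1-yl N,N-diisopropylcarbamate (sparteine complex) | [Li][C@H](C/C=C(\C)CC/C=C(/C)CCC=C(C)C)OC(=O)N(C(C)C)C(C)C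
F5 | step 7 | lithium boronate complex of F4 and 11, (1R)-configured at the carbamate carbon | [Li+].CC(C)(C)[Si](C)(C)OCCCC[B-]1(OC(C)(C)C(C)(C)O1)[C@H](C/C=C(\C)CC/C=C(/C)CCC=C(C)C)OC(=O)N(C(C)C)C(C)C
F6 | step 12 | methyl (5R,7E,11Z)-2-(diethoxyphosphanyl)-8,12,16-trimethyl-5-(prop-1-en-2-yl)heptadeca-7,11,15-trienoate | C=C(C)[C@@H](C/C=C(\C)CC/C=C(/C)CCC=C(C)C)CCC(C(=O)OC)P(OCC)OCC
F7 | step 12 | methyl (5R,7E,11Z)-2-(diethoxyphosphoryl)-8,12,16-trimethyl-5-(prop-1-en-2-yl)heptadeca-7,11,15-trienoate | C=C(C)[C@@H](C/C=C(\C)CC/C=C(/C)CCC=C(C)C)CCC(C(=O)OC)P(=O)(OCC)OCC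
F8 | step 12 | methyl (5R,7E,11Z)-2-{bis[(trimethylsilyl)oxy]phosphoryl}-8,12,16-trimethyl-5-(prop-1-en-2-yl)heptadeca-7,11,15-trienoate | C=C(C)[C@@H](C/C=C(\C)CC/C=C(/C)CCC=C(C)C)CCC(C(=O)OC)P(=O)(O[Si](C)(C)C)O[Si](C)(C)C
F9 | step 12 | methyl (5R,7E,11Z)-2-(dichlorophosphoryl)-8,12,16-trimethyl-5-(prop-1-en-2-yl)heptadeca-7,11,15-trienoate | C=C(C)[C@@H](C/C=C(\C)CC/C=C(/C)CCC=C(C)C)CCC(C(=O)OC)P(=O)(Cl)Cl
F10 | step 3 | (1E,5Z)-1-iodo-2,6,10-trimethylundeca-1,5,9-triene | I/C=C(\C)CC/C=C(/C)CCC=C(C)C
F11 | step 3 | (1E,5Z)-1-lithio-2,6,10-trimethylundeca-1,5,9-triene | [Li]/C=C(\C)CC/C=C(/C)CCC=C(C)C
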